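The constant we want is the rate at which D is wasted while it stands idle, and the earlier runs give a reading of it.

| setting | gamma | beta | eta | dawn | midnight | winter |
|---|---|---|---|---|---|---|
| X | 0.50 M | 0.50 M | 0.50 M | 0.50 M | 0.50 M (fed, over 1.5 h) | 0.50 M |
| D | 0.30 M | 0.20 M | 0.45 M | 0.300 M | 0.300 M | 0.300 M (fed, over 1.5 h) |
| remark | run made earlier | run made earlier | run made earlier | everything together at the start | all else is in the flask from the start; the feed brings no volume worth counting | all else is in the flask from the start; the feed brings no volume worth counting |
| time |  |  |  | 4.0 h | 4.0 h | 4.0 h |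

- gamma (time / h: Z / %): 0.200: 48.3; 0.667: 51.2; 1.00: 51.0; 1.50: 51.0; 2.50: 51.7; 3.00: 51.5; 4.00: 51.6
- beta (time / h: Z / %): 0.167: 35.8; 0.500: 36.4; 0.833: 36.0; 1.33: 36.6; 2.00: 35.3; 2.50: 36.2; 3.00: 36.4
- eta (time / h: Z / %): 0.250: 55.6; 0.417: 63.4; 0.667: 67.1; 0.833: 68.7; 1.33: 67.1; 2.00: 68.5; 3.00: 68.0

(readings scatter by 0.5 percentage points)

- the flask that comes out highest in amount of Z, in percent of the X charged, or "all alike" when all lie within 1.5 percentage points (dawn / midnight / winter / all alike)
- Z at the end, in percent of the X charged, dawn
- Z at the end, in percent of the X charged, midnight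
- Z at the end, in percent of the X charged, winter



Z levels off in each run, and the Z made per D charged, read at the last point, falls as the charge rises: 0.910 at 0.20 M, 0.860 at 0.30 M, 0.756 at 0.45 M. If D, the limiting reagent, is used at a steady rate, its mean idle time is the charge divided by 2 and by that rate. The gamma run's first reading gives 1.21 M/h, so the waste constant, the fraction of idle D lost per hour, reads 1.13 /h. The gap to the plateau in the eta run closes at 5.94 /h, which we take as the delay of X on its way to Z.

Dawn repeats gamma, so we expect about 51.6 %. Winter should stand above that, under the cap of 60.0 % set by its D. For midnight, a ceiling lets each X become Z on arrival while D wastes: 41.4 %. Counting the delay of X tightens it to 36.0 %. A floor lets D stand idle until the middle of the feed and counts the survivors: 25.8 %.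

The forecast chose winter, with 51.5 %, 39 % and 52 % for dawn, midnight and winter: “A rough stepwise estimate puts midnight near 39%”. That midnight figure lies above our ceiling.

The flasks give 51.3 %, 31.2 % and 54.1 %, so winter comes out highest, and midnight lands inside our bracket.

    X ⇌ J (K = 0.857, k = 0.0898 /min)
    X + D → G (k = 0.0230 /M/min)
    D + J → Z (k = 34.6 /M/min)
    D → Q (k = 0.0239 /min)
    2 X → L (k = 0.0697 /M/min)

The feed of midnight runs 1.5 h, longer than the 0.887 h that our reading of the waste constant gives as the life of idle D, and midnight ends with 0.139 M of Q, which is 46.4 % of its D. In the flask like winter but with 0.12 M of D, fed over the same 1.5 h, Q is 0.00101 M, which is 0.842 % of its D, and Z reaches 23.8 %.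

All runs were generated by integration for an exercise; scatter was added.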